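**Strategy.** Everything rests on cutting the C4–C5 bond of ring A (C1–C2–C3–C4–C5–C9). The C2(=O)–C3H=C4(OEt) vinylogous ester of the O-ethyl-protected core is treated as the adduct of enol carbon C5 of the ring B ketone (C9) and an ethoxy ynone hanging from C1. One gold-catalysed 6-endo-dig carbocyclization therefore closes ring A, creates the quaternary C5 bridgehead and delivers the 2,4-dione already protected. The precursor is an enantiopure cyclohexenyl silyl ether (C5 geranyl, C7 prenyl, C8 gem-dimethyl) whose quaternary C1 carries prenyl and the 3-ethoxypropynoyl group; C7 is set by an auxiliary-controlled Michael addition, C1 by an anti-selective aldol.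

Key step: step 14

Remark: ring carbons of all intermediates are referred to by their target locants (C9 ketone carbon, C1, C8 = CMe2, C7, C6, C5). Prenyl = 3-methylbut-2-en-1-yl, geranyl = (2E)-3,7-dimethylocta-2,6-dien-1-yl. Acid 1 is assumed to be a purchasable building block.

**Route**

Step 1
Reactants: 1 5-methylhex-4-enoic acid; 2 tributyl(vinyl)stannane
Product: 4 7-methylocta-1,6-dien-3-one, via 5-methylhex-4-enoyl chloride 3 (not isolated)
Conditions: (COCl)2, DMF (cat.), CH2Cl2, 0 °C → rt; evaporate; then 2, Pd(PPh3)4 (2 mol %), toluene, 50 °C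
Reagents that add atoms: none
Why: Migita–Kosugi–Stille acylation, in which the acid chloride adds oxidatively to zerovalent palladium and the vinyl group is transferred from tin in preference to butyl, should give the vinyl ketone without touching the trisubstituted alkene.

Step 2
Reactants: 1 5-methylhex-4-enoic acid; 5 (R)-4-benzyl-1,3-oxazolidin-2-one
Product: 7 (R)-4-benzyl-3-(5-methylhex-4-enoyl)-1,3-oxazolidin-2-one, via mixed pivalic anhydride 6 (not isolated)
Conditions: t-BuCOCl, Et3N, THF, −20 °C; then LiCl, 5, −20 °C → rt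
Reagents that add atoms: none
Why: N-acylation of the oxazolidinone through the mixed anhydride should be clean because the hindered pivaloyl carbonyl is not attacked.

Step 3
Reactants: 7 (R)-4-benzyl-3-(5-methylhex-4-enoyl)-1,3-oxazolidin-2-one; 4 7-methylocta-1,6-dien-3-one
Product: 9 (R)-4-benzyl-3-[(R)-9-methyl-2-(3-methylbut-2-en-1-yl)-5-oxodec-8-enoyl]-1,3-oxazolidin-2-one, via chlorotitanium Z-enolate 8 (not isolated)
Conditions: TiCl4, Ti(OiPr)4 (3:1), iPr2NEt, CH2Cl2, 0 °C; then 4, 0 °C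
Reagents that add atoms: none
Why: In this oxazolidinone-controlled asymmetric Michael addition the chelated Z titanium enolate should add to the vinyl ketone on the face opposite the benzyl group, which sets C7 (R here, the prenyl-bearing centre of the target).

Step 4
Reactants: 9 (R)-4-benzyl-3-[(R)-9-methyl-2-(3-methylbut-2-en-1-yl)-5-oxodec-8-enoyl]-1,3-oxazolidin-2-one
Product: 10 (R)-2,4-bis(3-methylbut-2-en-1-yl)cyclohexane-1,3-dione
Conditions: LiN(SiMe3)2 (2.2 equiv), THF, −78 → 0 °C; then 1 M HCl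
Reagents that add atoms: none
Why: Intramolecular Claisen (Dieckmann-type) condensation, in which the C1 ketone enolate acylates itself on the activated exocyclic imide carbonyl through a six-membered transition state and expels the auxiliary, should preserve C7 because the alpha-branched imide enolizes slowly and the product is stored as its dionate.

Step 5
Reactants: 10 (R)-2,4-bis(3-methylbut-2-en-1-yl)cyclohexane-1,3-dione
Product: 11 (R)-3-methoxy-2,6-bis(3-methylbut-2-en-1-yl)cyclohex-2-en-1-one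
Conditions: HC(OMe)3, TsOH·H2O (cat.), MeOH, rt
Reagents that add atoms: trimethyl orthoformate, COC(OC)OC
Why: Acid-catalysed enol etherification under thermodynamic control should place the methoxy group on C9, away from the C7 prenyl group (less allylic strain), the minor regioisomer being removed by chromatography.

Step 6
Reactants: 11 (R)-3-methoxy-2,6-bis(3-methylbut-2-en-1-yl)cyclohex-2-en-1-one
Product: 13 (R)-3-methyl-2,4-bis(3-methylbut-2-en-1-yl)cyclohex-2-en-1-one, via tertiary allylic alcohol 12 (not isolated)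
Conditions: MeLi, THF, −78 → 0 °C; then 1 M HCl, THF, rt
Reagents that add atoms: methyllithium, [Li]C
Why: Stork–Danheiser carbonyl transposition, 1,2-addition to the C8 carbonyl of the vinylogous ester followed by acid hydrolysis of the enol ether with loss of methanol, should give the 2,3,4-trisubstituted enone with C7 untouched.

Step 7
Reactants: 13 (R)-3-methyl-2,4-bis(3-methylbut-2-en-1-yl)cyclohex-2-en-1-one
Product: 14 (R)-{[3,3-dimethyl-2,4-bis(3-methylbut-2-en-1-yl)cyclohex-1-en-1-yl]oxy}trimethylsilane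
Conditions: Me2CuLi (from CuI and 2 MeLi), Me3SiCl, THF/Et2O, −78 → −20 °C; Et3N
Reagents that add atoms: lithium dimethylcuprate, [Li+].C[Cu-]C; chlorotrimethylsilane, C[Si](C)(C)Cl
Why: Silyl chloride-accelerated conjugate addition of the cuprate should build the C8 gem-dimethyl group and trap the enolate regiospecifically as the C9=C1 silyl enol ether, with no stereocentre being formed.

Step 8
Reactants: 14 (R)-{[3,3-dimethyl-2,4-bis(3-methylbut-2-en-1-yl)cyclohex-1-en-1-yl]oxy}trimethylsilane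
Product: 16 (2S,4R)-2-(hydroxymethyl)-3,3-dimethyl-2,4-bis(3-methylbut-2-en-1-yl)cyclohexan-1-one, via lithium enolate 15 (not isolated)
Conditions: MeLi, THF, 0 °C → rt; then CH2O (gas, from cracked paraformaldehyde), −78 °C; H2O
Reagents that add atoms: formaldehyde, C=O
Why: Aldol addition of the regiodefined lithium enolate to monomeric formaldehyde should occur axially at C1 of the half-chair on the face anti to the C7 prenyl group (the other axial path is syn-axial to that group or eclipses the axial C8 methyl), so CH2OH ends trans to the C7 prenyl and C1 is set by 1,3-induction.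

Step 9
Reactants: 16 (2S,4R)-2-(hydroxymethyl)-3,3-dimethyl-2,4-bis(3-methylbut-2-en-1-yl)cyclohexan-1-one; 17 geranyl bromide
Product: 19 (2S,4S,6RS)-6-[(2E)-3,7-dimethylocta-2,6-dien-1-yl]-2-(hydroxymethyl)-3,3-dimethyl-2,4-bis(3-methylbut-2-en-1-yl)cyclohexan-1-one, via dilithio alkoxide enolate 18 (not isolated)
Conditions: LiN(iPr)2 (2.2 equiv), THF, −78 → −40 °C; then 17, −78 → −20 °C
Reagents that add atoms: none
Why: Enolate alkylation of the alkoxide–enolate dianion should be regiospecific because C5 is the only enolizable carbon, and the C5 epimers are carried on since C5 becomes trigonal in step 11.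

Step 10
Reactants: 19 (2S,4S,6RS)-6-[(2E)-3,7-dimethylocta-2,6-dien-1-yl]-2-(hydroxymethyl)-3,3-dimethyl-2,4-bis(3-methylbut-2-en-1-yl)cyclohexan-1-one
Product: 20 (1S,3RS,5S)-3-[(2E)-3,7-dimethylocta-2,6-dien-1-yl]-6,6-dimethyl-1,5-bis(3-methylbut-2-en-1-yl)-2-oxocyclohexane-1-carbaldehyde
Conditions: Dess–Martin periodinane, NaHCO3, CH2Cl2, 0 °C
Reagents that add atoms: none
Why: Buffered Dess–Martin oxidation of the neopentyl primary alcohol should give the non-enolizable beta-keto aldehyde without retro-aldol cleavage or alkene oxidation.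

Step 11
Reactants: 20 (1S,3RS,5S)-3-[(2E)-3,7-dimethylocta-2,6-dien-1-yl]-6,6-dimethyl-1,5-bis(3-methylbut-2-en-1-yl)-2-oxocyclohexane-1-carbaldehyde
Product: 21 (1R,5S)-2-[(tert-butyldimethylsilyl)oxy]-3-[(2E)-3,7-dimethylocta-2,6-dien-1-yl]-6,6-dimethyl-1,5-bis(3-methylbut-2-en-1-yl)cyclohex-2-ene-1-carbaldehyde
Conditions: TBSOTf, Et3N, CH2Cl2, 0 °C → rt
Reagents that add atoms: tert-butyldimethylsilyl trifluoromethanesulfonate, CC(C)(C)[Si](C)(C)OS(=O)(=O)C(F)(F)F
Why: Soft enolization with silyl triflate and amine can remove only the C5 hydrogen, so a single tetrasubstituted silyl enol ether should form, while the aldehyde, lacking alpha-hydrogens, is returned unchanged on work-up.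

Step 12
Reactants: 21 (1R,5S)-2-[(tert-butyldimethylsilyl)oxy]-3-[(2E)-3,7-dimethylocta-2,6-dien-1-yl]-6,6-dimethyl-1,5-bis(3-methylbut-2-en-1-yl)cyclohex-2-ene-1-carbaldehyde; 22 ethyl ethynyl ether
Product: 24 1-{(1S,5S)-2-[(tert-butyldimethylsilyl)oxy]-3-[(2E)-3,7-dimethylocta-2,6-dien-1-yl]-6,6-dimethyl-1,5-bis(3-methylbut-2-en-1-yl)cyclohex-2-en-1-yl}-3-ethoxyprop-2-yn-1-ol (carbinol epimers), via lithium ethoxyacetylide 23 (not isolated)
Conditions: n-BuLi, THF, −78 °C; then 21, −78 °C; aq. NaHCO3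
Reagents that add atoms: none
Why: 1,2-Addition of the slim lithium alkoxyacetylide to the hindered aldehyde should be clean because the ketone is masked as its silyl enol ether, which rules out both competing addition and retro-aldol cleavage.

Step 13
Reactants: 24 1-{(1S,5S)-2-[(tert-butyldimethylsilyl)oxy]-3-[(2E)-3,7-dimethylocta-2,6-dien-1-yl]-6,6-dimethyl-1,5-bis(3-methylbut-2-en-1-yl)cyclohex-2-en-1-yl}-3-ethoxyprop-2-yn-1-ol
Product: 25 1-{(1R,5S)-2-[(tert-butyldimethylsilyl)oxy]-3-[(2E)-3,7-dimethylocta-2,6-dien-1-yl]-6,6-dimethyl-1,5-bis(3-methylbut-2-en-1-yl)cyclohex-2-en-1-yl}-3-ethoxyprop-2-yn-1-one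
Conditions: MnO2 (activated, excess), CH2Cl2, rt; used at once
Reagents that add atoms: none
Why: Neutral MnO2 oxidation of the propargylic alcohol should give the push–pull ynone while leaving the acid-sensitive ynol ether and the silyl enol ether intact, so the ynone never meets a strong base.

Step 14
Reactants: 25 1-{(1R,5S)-2-[(tert-butyldimethylsilyl)oxy]-3-[(2E)-3,7-dimethylocta-2,6-dien-1-yl]-6,6-dimethyl-1,5-bis(3-methylbut-2-en-1-yl)cyclohex-2-en-1-yl}-3-ethoxyprop-2-yn-1-one
Product: 26 (1S,5R,7S)-5-[(2E)-3,7-dimethylocta-2,6-dien-1-yl]-4-ethoxy-8,8-dimethyl-1,7-bis(3-methylbut-2-en-1-yl)bicyclo[3.3.1]non-3-ene-2,9-dione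
Conditions: Ph3PAuNTf2 (5 mol %), i-PrOH (2 equiv), CH2Cl2, 0 °C → rt
Reagents that add atoms: none
Why: Proposed new method: the cationic monovalent gold centre binds the C3≡C4 triple bond, whose polarization by the C2 carbonyl and the ethoxy group makes C4 the electrophilic carbon; C5 of the silyl enol ether attacks it anti to gold, the silyl oxocarbenium ion hands its silyl group to propan-2-ol, and the liberated proton cleaves the C3–Au bond. The closest known reaction type is the gold-catalysed carbocyclization of silyl enol ethers onto tethered alkynes and ynones that gives bicyclo[3.3.1]nonenones, the 3-alkoxy ynone acceptor being the untested element. Ring A is closed in a 6-endo-dig mode. The new C5 stereocentre is fixed by the tether, because the ynone hangs from C1 and C4 can reach C5 only on the face that makes the one-carbon C9 bridge cis, which is the target configuration. The step needs 6-endo attack at C4 instead of 5-exo attack at C3, and it needs the enol ether and not a prenyl or geranyl alkene as nucleophile; the first is secured by the matched ynone and ynol ether polarization, the second by the far higher nucleophilicity of the enol ether and by the quaternary C1, which leaves C5 as the only enol carbon. A hindered alcohol instead of water is the silyl acceptor so that hydration of the ynol ether is suppressed.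

Step 15
Reactants: 27 3,4-dihydroxybenzoic acid
Product: 29 3,4-bis[(tert-butyldimethylsilyl)oxy]benzoic acid, via tris-silylated acid 28 (not isolated)
Conditions: TBSCl (3.3 equiv), imidazole, DMF, rt; then AcOH/THF/H2O, rt
Reagents that add atoms: tert-butyldimethylsilyl chloride, CC(C)(C)[Si](C)(C)Cl
Why: Exhaustive silylation followed by selective hydrolysis of the labile silyl ester should leave both phenols protected as silyl ethers.

Step 16
Reactants: 29 3,4-bis[(tert-butyldimethylsilyl)oxy]benzoic acid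
Product: 30 3,4-bis[(tert-butyldimethylsilyl)oxy]benzoyl chloride
Conditions: (COCl)2, DMF (cat.), CH2Cl2, 0 °C → rt; evaporate
Reagents that add atoms: oxalyl chloride, O=C(Cl)C(=O)Cl
Why: Acid chloride formation through the Vilsmeier-type chloroiminium catalyst is mild enough for aryl silyl ethers.

Step 17
Reactants: 26 (1S,5R,7S)-5-[(2E)-3,7-dimethylocta-2,6-dien-1-yl]-4-ethoxy-8,8-dimethyl-1,7-bis(3-methylbut-2-en-1-yl)bicyclo[3.3.1]non-3-ene-2,9-dione; 30 3,4-bis[(tert-butyldimethylsilyl)oxy]benzoyl chloride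
Product: 32 (1R,5R,7S)-3-{3,4-bis[(tert-butyldimethylsilyl)oxy]benzoyl}-5-[(2E)-3,7-dimethylocta-2,6-dien-1-yl]-4-ethoxy-8,8-dimethyl-1,7-bis(3-methylbut-2-en-1-yl)bicyclo[3.3.1]non-3-ene-2,9-dione, via C3-lithio vinylogous ester 31 (not isolated)
Conditions: lithium 2,2,6,6-tetramethylpiperidide (from the amine and n-BuLi), THF, −78 °C; then 30, −78 → −40 °C
Reagents that add atoms: none
Why: Vinylic lithiation at C3 (alpha to the C2 carbonyl and stabilized by the C4 ethoxy group) followed by C-acylation should be site-selective because both bridgeheads are quaternary and the hindered amide neither adds to nor reduces the ketones.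

Step 18
Reactants: 32 (1R,5R,7S)-3-{3,4-bis[(tert-butyldimethylsilyl)oxy]benzoyl}-5-[(2E)-3,7-dimethylocta-2,6-dien-1-yl]-4-ethoxy-8,8-dimethyl-1,7-bis(3-methylbut-2-en-1-yl)bicyclo[3.3.1]non-3-ene-2,9-dione
Product: 33 (1R,5R,7S)-3-(3,4-dihydroxybenzoyl)-5-[(2E)-3,7-dimethylocta-2,6-dien-1-yl]-4-hydroxy-8,8-dimethyl-1,7-bis(3-methylbut-2-en-1-yl)bicyclo[3.3.1]non-3-ene-2,9-dione (CNP0160101.4)
Conditions: LiOH, dioxane/H2O (degassed, Ar), 60 °C; then 1 M HCl, 0 °C
Reagents that add atoms: lithium hydroxide, [Li+].[OH-]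
Why: Hydroxide should add at C4 of the doubly activated vinylogous ester and expel ethoxide (addition–elimination) while cleaving both aryl silyl ethers, and cold acidification then releases the enolized triketone and the catechol without acid-induced cyclization onto the prenyl groups.

**Compound list**

1 | 5-methylhex-4-enoic acid | CC(C)=CCCC(=O)O | starting material
2 | tributyl(vinyl)stannane | C=C[Sn](CCCC)(CCCC)CCCC | starting material
3 | 5-methylhex-4-enoyl chloride | CC(C)=CCCC(=O)Cl | intermediate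
4 | 7-methylocta-1,6-dien-3-one | C=CC(=O)CCC=C(C)C | intermediate
5 | (R)-4-benzyl-1,3-oxazolidin-2-one | O=C1N[C@H](Cc2ccccc2)CO1 | starting material
6 | 5-methylhex-4-enoic pivalic anhydride | CC(C)=CCCC(=O)OC(=O)C(C)(C)C | intermediate
7 | (R)-4-benzyl-3-(5-methylhex-4-enoyl)-1,3-oxazolidin-2-one | CC(C)=CCCC(=O)N1[C@H](Cc2ccccc2)COC1=O | intermediate
8 | dichloro(isopropoxy)titanium Z-enolate of 7 | CC(C)=CC/C=C(\O[Ti](Cl)(Cl)OC(C)C)N1[C@H](Cc2ccccc2)COC1=O | intermediate
9 | (R)-4-benzyl-3-[(R)-9-methyl-2-(3-methylbut-2-en-1-yl)-5-oxodec-8-enoyl]-1,3-oxazolidin-2-one | O=C([C@@H](CC=C(C)C)CCC(=O)CCC=C(C)C)N1[C@H](Cc2ccccc2)COC1=O | intermediate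
10 | (R)-2,4-bis(3-methylbut-2-en-1-yl)cyclohexane-1,3-dione (drawn as the diketo form) | O=C1CC[C@H](CC=C(C)C)C(=O)C1CC=C(C)C | intermediate
11 | (R)-3-methoxy-2,6-bis(3-methylbut-2-en-1-yl)cyclohex-2-en-1-one | COC1=C(CC=C(C)C)C(=O)[C@@H](CC=C(C)C)CC1 | intermediate
12 | (6R)-3-methoxy-1-methyl-2,6-bis(3-methylbut-2-en-1-yl)cyclohex-2-en-1-ol (carbinol epimers) | COC1=C(CC=C(C)C)C(C)(O)[C@@H](CC=C(C)C)CC1 | intermediate
13 | (R)-3-methyl-2,4-bis(3-methylbut-2-en-1-yl)cyclohex-2-en-1-one | O=C1CC[C@H](CC=C(C)C)C(C)=C1CC=C(C)C | intermediate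
14 | (R)-{[3,3-dimethyl-2,4-bis(3-methylbut-2-en-1-yl)cyclohex-1-en-1-yl]oxy}trimethylsilane | C[Si](C)(C)OC1=C(CC=C(C)C)C(C)(C)[C@@H](CC=C(C)C)CC1 | intermediate
15 | lithium enolate corresponding to 14 | [Li]OC1=C(CC=C(C)C)C(C)(C)[C@@H](CC=C(C)C)CC1 | intermediate
16 | (2S,4R)-2-(hydroxymethyl)-3,3-dimethyl-2,4-bis(3-methylbut-2-en-1-yl)cyclohexan-1-one (CH2OH trans to the 4-prenyl group) | O=C1CC[C@H](CC=C(C)C)C(C)(C)[C@@]1(CC=C(C)C)CO | intermediate
17 | geranyl bromide | CC(C)=CCC/C(C)=C/CBr | starting material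
18 | dilithium alkoxide enolate of 16 | [Li]OC1=CC[C@H](CC=C(C)C)C(C)(C)[C@@]1(CC=C(C)C)CO[Li] | intermediate
19 | (2S,4S,6RS)-6-[(2E)-3,7-dimethylocta-2,6-dien-1-yl]-2-(hydroxymethyl)-3,3-dimethyl-2,4-bis(3-methylbut-2-en-1-yl)cyclohexan-1-one | O=C1C(C/C=C(\C)CCC=C(C)C)C[C@H](CC=C(C)C)C(C)(C)[C@@]1(CC=C(C)C)CO | intermediate
20 | (1S,3RS,5S)-3-[(2E)-3,7-dimethylocta-2,6-dien-1-yl]-6,6-dimethyl-1,5-bis(3-methylbut-2-en-1-yl)-2-oxocyclohexane-1-carbaldehyde | O=C1C(C/C=C(\C)CCC=C(C)C)C[C@H](CC=C(C)C)C(C)(C)[C@@]1(CC=C(C)C)C=O | intermediate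
21 | (1R,5S)-2-[(tert-butyldimethylsilyl)oxy]-3-[(2E)-3,7-dimethylocta-2,6-dien-1-yl]-6,6-dimethyl-1,5-bis(3-methylbut-2-en-1-yl)cyclohex-2-ene-1-carbaldehyde | CC(C)=CCC/C(C)=C/CC1=C(O[Si](C)(C)C(C)(C)C)[C@](CC=C(C)C)(C=O)C(C)(C)[C@@H](CC=C(C)C)C1 | intermediate
22 | ethyl ethynyl ether | CCOC#C | starting material
23 | lithium ethoxyacetylide | CCOC#C[Li] | intermediate
24 | 1-{(1S,5S)-2-[(tert-butyldimethylsilyl)oxy]-3-[(2E)-3,7-dimethylocta-2,6-dien-1-yl]-6,6-dimethyl-1,5-bis(3-methylbut-2-en-1-yl)cyclohex-2-en-1-yl}-3-ethoxyprop-2-yn-1-ol (carbinol epimers) | CC(C)=CCC/C(C)=C/CC1=C(O[Si](C)(C)C(C)(C)C)[C@](CC=C(C)C)(C(O)C#COCC)C(C)(C)[C@@H](CC=C(C)C)C1 | intermediate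
25 | 1-{(1R,5S)-2-[(tert-butyldimethylsilyl)oxy]-3-[(2E)-3,7-dimethylocta-2,6-dien-1-yl]-6,6-dimethyl-1,5-bis(3-methylbut-2-en-1-yl)cyclohex-2-en-1-yl}-3-ethoxyprop-2-yn-1-one (key-step precursor) | CC(C)=CCC/C(C)=C/CC1=C(O[Si](C)(C)C(C)(C)C)[C@](CC=C(C)C)(C(=O)C#COCC)C(C)(C)[C@@H](CC=C(C)C)C1 | intermediate
26 | (1S,5R,7S)-5-[(2E)-3,7-dimethylocta-2,6-dien-1-yl]-4-ethoxy-8,8-dimethyl-1,7-bis(3-methylbut-2-en-1-yl)bicyclo[3.3.1]non-3-ene-2,9-dione (key-step product) | CC(C)=CCC/C(C)=C/C[C@@]12C[C@H](CC=C(C)C)C(C)(C)[C@@](CC=C(C)C)(C(=O)C=C1OCC)C2=O | intermediate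
27 | 3,4-dihydroxybenzoic acid | O=C(O)c1ccc(O)c(O)c1 | starting material
28 | tert-butyldimethylsilyl 3,4-bis[(tert-butyldimethylsilyl)oxy]benzoate | CC(C)(C)[Si](C)(C)OC(=O)c1ccc(O[Si](C)(C)C(C)(C)C)c(O[Si](C)(C)C(C)(C)C)c1 | intermediate
29 | 3,4-bis[(tert-butyldimethylsilyl)oxy]benzoic acid | O=C(O)c1ccc(O[Si](C)(C)C(C)(C)C)c(O[Si](C)(C)C(C)(C)C)c1 | intermediate
30 | 3,4-bis[(tert-butyldimethylsilyl)oxy]benzoyl chloride | O=C(Cl)c1ccc(O[Si](C)(C)C(C)(C)C)c(O[Si](C)(C)C(C)(C)C)c1 | intermediate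
31 | 3-lithio derivative of 26 | CC(C)=CCC/C(C)=C/C[C@@]12C[C@H](CC=C(C)C)C(C)(C)[C@@](CC=C(C)C)(C(=O)C([Li])=C1OCC)C2=O | intermediate
32 | (1R,5R,7S)-3-{3,4-bis[(tert-butyldimethylsilyl)oxy]benzoyl}-5-[(2E)-3,7-dimethylocta-2,6-dien-1-yl]-4-ethoxy-8,8-dimethyl-1,7-bis(3-methylbut-2-en-1-yl)bicyclo[3.3.1]non-3-ene-2,9-dione | CC(C)=CCC/C(C)=C/C[C@@]12C[C@H](CC=C(C)C)C(C)(C)[C@@](CC=C(C)C)(C(=O)C(C(=O)c3ccc(O[Si](C)(C)C(C)(C)C)c(O[Si](C)(C)C(C)(C)C)c3)=C1OCC)C2=O | intermediate
33 | (1R,5R,7S)-3-(3,4-dihydroxybenzoyl)-5-[(2E)-3,7-dimethylocta-2,6-dien-1-yl]-4-hydroxy-8,8-dimethyl-1,7-bis(3-methylbut-2-en-1-yl)bicyclo[3.3.1]non-3-ene-2,9-dione | CC(C)=CCC/C(C)=C/C[C@@]12C[C@H](CC=C(C)C)C(C)(C)[C@@](CC=C(C)C)(C(=O)C(C(=O)c3ccc(O)c(O)c3)=C1O)C2=O | target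

**Step count and risk**

Total steps: 18. Longest linear sequence: 15 steps (steps 2–14, 17 and 18 from acid 1; the branch through step 1 is equally long).

Steps most likely to fail:

1. Step 14 (labelled new method). The gold-activated ynol ether may be consumed before the C–C bond forms, by addition of the alcohol, by hydration through adventitious water or by loss of ethylene. The C1 prenyl alkene may also compete as an enyne partner, or closure may go 5-exo. The fallback brings in the C4 oxygen after a cyclization of established type. Setting out from 21, HC≡CMgBr in THF should give the terminal propargylic alcohol F1. Double deprotonation with n-BuLi and bromination of the acetylide with CBr4 at −78 °C should give the bromoalkynyl carbinol F2, a halogenation that spares the silyl enol ether. MnO2 should then give the bromo ynone F3. The known gold-catalysed 6-endo-dig carbocyclization of a silyl enol ether onto a haloalkynyl ketone (Ph3PAuNTf2, i-PrOH, CH2Cl2) should give the 4-bromo bicyclic enone F4. Addition–elimination with NaOEt in EtOH replaces bromide by ethoxide and comes back to the route at 26.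

2. Step 8. Proton transfer or retro-aldol loss of formaldehyde at the very congested enolate, and incomplete facial selectivity at C1, may erode the yield. The fallback introduces the one-carbon unit on the silyl enol ether as an oxocarbenium ion, at the aldehyde oxidation level and irreversibly. Setting out from 14, trimethyl orthoformate and catalytic TMSOTf (Mukaiyama-type alkylation, CH2Cl2, −78 °C) should give the beta-keto dimethyl acetal F5, again anti to the C7 prenyl group. LiN(iPr)2 and 17 then alkylate C5 to give the geranylated keto acetal F6. Mild aqueous acid (pyridinium tosylate, acetone/H2O) unmasks the aldehyde and comes back to the route at 20.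

3. Step 11. Silyl triflate activation of the free aldehyde, leading to Prins-type closure with a neighbouring alkene, may outrun the slow enolization of the hindered ketone. The fallback unveils the aldehyde only after the enol ether is in place. Setting out from 19, pivaloyl chloride (pyridine, DMAP) should give the hydroxymethyl pivalate F7. KN(SiMe3)2 and TBSOTf (THF, −78 °C) should convert the ketone into the silyl enol ether pivalate F8. iBu2AlH (CH2Cl2, −78 °C) then removes the ester to give the silyl enol ether alcohol F9, and Dess–Martin oxidation comes back to the route at 21.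

**Further compounds**

F1 | step 14 | 1-{(5S)-2-[(tert-butyldimethylsilyl)oxy]-3-geranyl-6,6-dimethyl-1,5-diprenylcyclohex-2-en-1-yl}prop-2-yn-1-ol (ring configuration as in 21) | CC(C)=CCC/C(C)=C/CC1=C(O[Si](C)(C)C(C)(C)C)[C@](CC=C(C)C)(C(O)C#C)C(C)(C)[C@@H](CC=C(C)C)C1
F2 | step 14 | 3-bromo analogue of F1 (3-bromoprop-2-yn-1-ol) | CC(C)=CCC/C(C)=C/CC1=C(O[Si](C)(C)C(C)(C)C)[C@](CC=C(C)C)(C(O)C#CBr)C(C)(C)[C@@H](CC=C(C)C)C1
F3 | step 14 | 3-bromoprop-2-yn-1-one corresponding to 25 (Br in place of OEt) | CC(C)=CCC/C(C)=C/CC1=C(O[Si](C)(C)C(C)(C)C)[C@](CC=C(C)C)(C(=O)C#CBr)C(C)(C)[C@@H](CC=C(C)C)C1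
F4 | step 14 | 4-bromo-5-geranyl-8,8-dimethyl-1,7-diprenylbicyclo[3.3.1]non-3-ene-2,9-dione (configuration as in 26) | CC(C)=CCC/C(C)=C/C[C@@]12C[C@H](CC=C(C)C)C(C)(C)[C@@](CC=C(C)C)(C(=O)C=C1Br)C2=O
F5 | step 8 | 2-(dimethoxymethyl)-3,3-dimethyl-2,4-diprenylcyclohexan-1-one (configuration as in 16) | O=C1CC[C@H](CC=C(C)C)C(C)(C)[C@@]1(CC=C(C)C)C(OC)OC
F6 | step 8 | 6-geranyl derivative of F5 (C6 epimers) | O=C1C(C/C=C(\C)CCC=C(C)C)C[C@H](CC=C(C)C)C(C)(C)[C@@]1(CC=C(C)C)C(OC)OC
F7 | step 11 | pivalate ester of 19 | O=C1C(C/C=C(\C)CCC=C(C)C)C[C@H](CC=C(C)C)C(C)(C)[C@@]1(CC=C(C)C)COC(=O)C(C)(C)C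
F8 | step 11 | tert-butyldimethylsilyl enol ether of F7 | CC(C)=CCC/C(C)=C/CC1=C(O[Si](C)(C)C(C)(C)C)[C@](CC=C(C)C)(COC(=O)C(C)(C)C)C(C)(C)[C@@H](CC=C(C)C)C1
F9 | step 11 | primary alcohol corresponding to 21 (CH2OH in place of CHO) | CC(C)=CCC/C(C)=C/CC1=C(O[Si](C)(C)C(C)(C)C)[C@](CC=C(C)C)(CO)C(C)(C)[C@@H](CC=C(C)C)C1
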